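**Plan**

- Retrosynthesis: the N-oxide oxygen is taken off, then N4–C26, C26–C25 and C2–C3 are cut in one operation (iminium formation, then azomethine ylide [3+2]). This is possible because N4 and C26 are common to the piperidine (N4, C6, C14, C15, C22, C26) and the pyrrolidine (C2, C3, N4, C26, C25), and C26 also sits in the cyclopentane (C22–C26), so one iminium carbon at C26 can start all three rings.
- The amino aldehyde is then cut at O17–C18 and C21–C22 (allyl group, hydroboration, oxidative lactonisation), C15–C22 (ester aldol), C6–N (sigmatropic transfer from C8–O), C14–C15 (vinylogous aldol), and C6=C7 / C11–C12 (aldol condensation / conjugate addition on cyclopent-2-en-1-one).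
- Forward ring order: five-membered carbocycle (from cyclopentenone), six-membered carbocycle, δ-lactone, then piperidine, cyclopentane and pyrrolidine together in the cascade.
- Stereochemistry: C11 from a chiral copper catalyst; C14 by axial attack on the ring fixed by C11; C8 (temporary) from a CBS catalyst, and C6 from it by suprafacial [3,3] transfer; C15 by Felkin–Anh addition; C22 by chelate-controlled alkylation; C26, C25 and C2 from the tether and the Z alkene; N4 from the cage.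

Key step: step 23

Remark on labels: C1–C26 (N4, O5, O17, O19) are the atoms of the target SMILES read left to right and are used for all intermediates. "A" stands for the unit (4R,5S,7aR)-4-[(tert-butoxycarbonyl)(trimethylsilylmethyl)amino]-2,4,5,6,7,7a-hexahydro-1H-inden-5-yl. CIP descriptors at C11 and C22 change along the route only because substituent priorities change.

Assumptions: the carbinol carbon made in step 4 is carried as an epimer mixture, since it becomes the C15 ketone in step 11. In step 1 the ligand enantiomer that gives the S ketone is used.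

**Step 1**
Reactants: 1 2-(3-bromopropyl)-1,3-dioxolane; 2 cyclopent-2-en-1-one
Product: 4 (S)-3-[3-(1,3-dioxolan-2-yl)propyl]cyclopentan-1-one, via Grignard reagent 3 (not isolated)
Conditions: Mg, THF, 40 °C; then 2, CuBr·SMe2 (5 mol %), 1-[2-(diphenylphosphino)ferrocenyl]ethyl-dicyclohexylphosphine (6 mol %), t-BuOMe, −75 °C; aq. NH4Cl
Reagents that add atoms: none
Why: Copper-catalysed asymmetric conjugate addition of a Grignard reagent to a cyclic enone, in which the chiral diphosphine–copper complex chooses the enone face and so sets C11.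

**Step 2**
Reactants: 4 (S)-3-[3-(1,3-dioxolan-2-yl)propyl]cyclopentan-1-one
Product: 7 (3aS)-2,3,3a,4,5,6-hexahydro-1H-inden-1-one, via keto aldehyde 5 (not isolated), via aldol adduct 6 (not isolated)
Conditions: 1 M HCl, THF, 23 → 40 °C
Reagents that add atoms: none
Why: Acetal hydrolysis and intramolecular aldol condensation (6-enolexo attack of C7 on the C6 aldehyde, then dehydration into conjugation) close the six-membered carbocycle without touching C11.

**Step 3**
Reactants: 7 (3aS)-2,3,3a,4,5,6-hexahydro-1H-inden-1-one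
Product: 8 tert-butyl(dimethyl)[(7aS)-2,6,7,7a-tetrahydro-1H-inden-3-yloxy]silane
Conditions: TBSOTf, Et3N, CH2Cl2, 0 → 23 °C
Reagents that add atoms: tert-butyldimethylsilyl triflate, CC(C)(C)[Si](C)(C)OS(=O)(=O)C(F)(F)F
Why: Soft enolisation with O-silylation under equilibrating conditions should give the through-conjugated dienol ether (γ-deprotonation at C14), the more stable of the two possible silyloxy dienes.

**Step 4**
Reactants: 8 tert-butyl(dimethyl)[(7aS)-2,6,7,7a-tetrahydro-1H-inden-3-yloxy]silane; 9 acetaldehyde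
Product: 10 (3aS,6S)-6-(1-hydroxyethyl)-2,3,3a,4,5,6-hexahydro-1H-inden-1-one (carbinol epimers)
Conditions: TiCl4, CH2Cl2, −78 °C; aq. NaHCO3
Reagents that add atoms: none
Why: Vinylogous Mukaiyama aldol addition, in which the fully substituted C7 leaves only γ-attack at C14, and the aldehyde should enter axially, anti to the pseudoaxial C13–H of the sofa fixed by C11 (on the face opposite H11), so that H14 ends cis to H11.

**Step 5**
Reactants: 10 (3aS,6S)-6-(1-hydroxyethyl)-2,3,3a,4,5,6-hexahydro-1H-inden-1-one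
Product: 11 (3aS,6S)-6-[1-(triethylsilyloxy)ethyl]-2,3,3a,4,5,6-hexahydro-1H-inden-1-one
Conditions: Et3SiCl, imidazole, DMF, 0 °C
Reagents that add atoms: chlorotriethylsilane, CC[Si](Cl)(CC)CC
Why: Routine silylation of a secondary alcohol, which protects the carbinol during the carbamate chemistry.

**Step 6**
Reactants: 11 (3aS,6S)-6-[1-(triethylsilyloxy)ethyl]-2,3,3a,4,5,6-hexahydro-1H-inden-1-one
Product: 12 (1S,3aS,6S)-6-[1-(triethylsilyloxy)ethyl]-2,3,3a,4,5,6-hexahydro-1H-inden-1-ol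
Conditions: (R)-2-methyl-CBS-oxazaborolidine (0.2 equiv), BH3·SMe2, THF, −30 °C
Reagents that add atoms: none
Why: Corey–Bakshi–Shibata reduction, 1,2-selective, in which the catalyst tells the alkenyl side (large) from the ring CH2 (small) and should give the 8S alcohol with OH cis to H11 against the weak substrate bias.

**Step 7**
Reactants: 12 (1S,3aS,6S)-6-[1-(triethylsilyloxy)ethyl]-2,3,3a,4,5,6-hexahydro-1H-inden-1-ol; 13 trichloroacetyl isocyanate
Product: 15 (1S,3aS,6S)-6-[1-(triethylsilyloxy)ethyl]-2,3,3a,4,5,6-hexahydro-1H-inden-1-yl carbamate, via N-trichloroacetyl carbamate 14 (not isolated)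
Conditions: CH2Cl2, 0 °C; then K2CO3, MeOH, H2O, 0 °C
Reagents that add atoms: none
Why: Carbamoylation of an alcohol with an acyl isocyanate followed by mild methanolysis of the trichloroacetyl group is the standard way to a primary allylic carbamate and should spare the silyl ether.

**Step 8**
Reactants: 15 (1S,3aS,6S)-6-[1-(triethylsilyloxy)ethyl]-2,3,3a,4,5,6-hexahydro-1H-inden-1-yl carbamate
Product: 18 tert-butyl N-{(4R,5S,7aR)-5-[1-(triethylsilyloxy)ethyl]-2,4,5,6,7,7a-hexahydro-1H-inden-4-yl}carbamate, via allyl cyanate 16 (not isolated), via allyl isocyanate 17 (not isolated)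
Conditions: (CF3CO)2O, Et3N, CH2Cl2, −78 → 0 °C; then LiOt-Bu, THF, 0 → 23 °C
Reagents that add atoms: lithium tert-butoxide, [Li+].CC(C)(C)[O-]
Why: Dehydration to the allyl cyanate starts the allyl cyanate-to-isocyanate [3,3] rearrangement (Ichikawa), which carries nitrogen suprafacially from C8–O to C6 on the face anti to the C14 side chain (6R, N trans to C15), moves the alkene to C7=C8, and leaves an isocyanate that tert-butoxide captures as the Boc carbamate.

**Step 9**
Reactants: 18 tert-butyl N-{(4R,5S,7aR)-5-[1-(triethylsilyloxy)ethyl]-2,4,5,6,7,7a-hexahydro-1H-inden-4-yl}carbamate; 19 (trimethylsilyl)methyl trifluoromethanesulfonate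
Product: 20 tert-butyl N-{(4R,5S,7aR)-5-[1-(triethylsilyloxy)ethyl]-2,4,5,6,7,7a-hexahydro-1H-inden-4-yl}-N-[(trimethylsilyl)methyl]carbamate
Conditions: KN(SiMe3)2, THF, −78 °C; then 19, −78 → 23 °C
Reagents that add atoms: none
Why: SN2 N-alkylation of a carbamate anion with a primary triflate, an electrophile reactive enough for the hindered nitrogen, which also removes the N–H before the ketone chemistry.

**Step 10**
Reactants: 20 tert-butyl N-{(4R,5S,7aR)-5-[1-(triethylsilyloxy)ethyl]-2,4,5,6,7,7a-hexahydro-1H-inden-4-yl}-N-[(trimethylsilyl)methyl]carbamate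
Product: 21 tert-butyl N-[(4R,5S,7aR)-5-(1-hydroxyethyl)-2,4,5,6,7,7a-hexahydro-1H-inden-4-yl]-N-[(trimethylsilyl)methyl]carbamate
Conditions: PPTS, MeOH, 23 °C
Reagents that add atoms: none
Why: Acid-catalysed methanolysis cleaves the secondary triethylsilyl ether, while the Boc group and the C–Si bond of the silylmethyl group are stable to this weak acid.

**Step 11**
Reactants: 21 tert-butyl N-[(4R,5S,7aR)-5-(1-hydroxyethyl)-2,4,5,6,7,7a-hexahydro-1H-inden-4-yl]-N-[(trimethylsilyl)methyl]carbamate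
Product: 22 tert-butyl N-[(4R,5S,7aR)-5-acetyl-2,4,5,6,7,7a-hexahydro-1H-inden-4-yl]-N-[(trimethylsilyl)methyl]carbamate
Conditions: Dess–Martin periodinane, CH2Cl2, 0 → 23 °C
Reagents that add atoms: none
Why: Dess–Martin oxidation turns both carbinol epimers into the one C15 methyl ketone under near-neutral conditions that should not epimerise C14.

**Step 12**
Reactants: 23 pent-3-yn-1-ol
Product: 24 5-iodopent-2-yne
Conditions: I2, PPh3, imidazole, CH2Cl2, 0 °C
Reagents that add atoms: iodine, II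
Why: Appel-type iodination of a primary alcohol by SN2 displacement of the alkoxyphosphonium group.

**Step 13**
Reactants: 24 5-iodopent-2-yne; 25 dimethyl malonate
Product: 26 dimethyl 2-(pent-3-yn-1-yl)propanedioate
Conditions: NaH, THF/DMF, 0 → 50 °C
Reagents that add atoms: none
Why: Malonic ester alkylation, in which the soft malonate anion substitutes the primary iodide with little elimination.

**Step 14**
Reactants: 26 dimethyl 2-(pent-3-yn-1-yl)propanedioate
Product: 27 methyl hept-5-ynoate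
Conditions: LiCl, H2O, DMSO, 150 °C
Reagents that add atoms: none
Why: Krapcho dealkoxycarbonylation removes one ester group of a malonate.

**Step 15**
Reactants: 22 tert-butyl N-[(4R,5S,7aR)-5-acetyl-2,4,5,6,7,7a-hexahydro-1H-inden-4-yl]-N-[(trimethylsilyl)methyl]carbamate; 27 methyl hept-5-ynoate
Product: 28 methyl (3R)-3-A-3-hydroxy-2-(pent-3-yn-1-yl)butanoate (both C2 epimers)
Conditions: LiN(i-Pr)2 (LDA), THF, −78 °C, 27; then 22, −78 °C; AcOH
Reagents that add atoms: none
Why: Aldol addition of an ester lithium enolate to a methyl ketone, in which Felkin–Anh attack anti to the bulky nitrogen-bearing C6 (no N–H is left for chelation) should set C15 as 15R, while C22 forms as a mixture that step 16 erases.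

**Step 16**
Reactants: 28 methyl (3R)-3-A-3-hydroxy-2-(pent-3-yn-1-yl)butanoate; 29 3-bromoprop-1-ene
Product: 30 methyl (2R,3R)-2-allyl-3-A-3-hydroxy-2-(pent-3-yn-1-yl)butanoate
Conditions: LiN(i-Pr)2 (2.5 equiv), THF/DMPU, −78 → −30 °C; then 29; AcOH
Reagents that add atoms: none
Why: Fráter–Seebach alkylation, in which the lithium alkoxide–enolate chelate takes the allyl group on the face of the small C15 methyl, anti to unit A, and so sets the quaternary C22 whatever the C22 configuration of 28 was.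

**Step 17**
Reactants: 30 methyl (2R,3R)-2-allyl-3-A-3-hydroxy-2-(pent-3-yn-1-yl)butanoate
Product: 31 (2S,3R)-2-allyl-3-A-2-(pent-3-yn-1-yl)butane-1,3-diol
Conditions: i-Bu2AlH, CH2Cl2, −78 → 0 °C; aq. potassium sodium tartrate
Reagents that add atoms: none
Why: Hydride reduction of the ester to the primary alcohol, at a temperature at which i-Bu2AlH should leave the tertiary carbamate and the alkyne alone.

**Step 18**
Reactants: 31 (2S,3R)-2-allyl-3-A-2-(pent-3-yn-1-yl)butane-1,3-diol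
Product: 32 (2R,3R)-2-allyl-3-A-3-hydroxy-2-(pent-3-yn-1-yl)butanal
Conditions: TEMPO (0.1 equiv), PhI(OAc)2, CH2Cl2, 23 °C
Reagents that add atoms: none
Why: Oxoammonium (TEMPO) oxidation is selective for the primary alcohol, the tertiary alcohol is inert, and the α-quaternary aldehyde cannot enolise.

**Step 19**
Reactants: 32 (2R,3R)-2-allyl-3-A-3-hydroxy-2-(pent-3-yn-1-yl)butanal
Product: 33 (2R,3R)-3-allyl-2-A-3-(dimethoxymethyl)oct-6-yn-2-ol
Conditions: HC(OMe)3, MeOH, PPTS (cat.), 40 °C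
Reagents that add atoms: trimethyl orthoformate, COC(OC)OC; methanol, CO
Why: Acid-catalysed acetalisation masks the aldehyde against the borane and the oxidant of the next two steps.

**Step 20**
Reactants: 33 (2R,3R)-3-allyl-2-A-3-(dimethoxymethyl)oct-6-yn-2-ol
Product: 35 (4R,5R)-5-A-4-(dimethoxymethyl)-4-(pent-3-yn-1-yl)hexane-1,5-diol, via alkylborane 34 (not isolated)
Conditions: 9-BBN, THF, 0 → 23 °C; then NaOH, H2O2, 0 °C
Reagents that add atoms: hydrogen peroxide, OO
Why: Anti-Markovnikov hydroboration–oxidation, in which 9-BBN takes the terminal alkene far faster than the trisubstituted ring alkene or the internal alkyne.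

**Step 21**
Reactants: 35 (4R,5R)-5-A-4-(dimethoxymethyl)-4-(pent-3-yn-1-yl)hexane-1,5-diol
Product: 38 (5R,6R)-6-A-5-(dimethoxymethyl)-6-methyl-5-(pent-3-yn-1-yl)tetrahydro-2H-pyran-2-one, via hydroxy aldehyde 36 (not isolated), via lactol 37 (not isolated)
Conditions: TEMPO (0.2 equiv), PhI(OAc)2 (2.5 equiv), CH2Cl2, 23 °C
Reagents that add atoms: none
Why: Oxidative lactonisation of a 1,5-diol, in which the primary alcohol is oxidised to the aldehyde, the tertiary C15–OH closes the six-membered lactol (6-exo-trig), and a second oxidation gives the δ-lactone.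

**Step 22**
Reactants: 38 (5R,6R)-6-A-5-(dimethoxymethyl)-6-methyl-5-(pent-3-yn-1-yl)tetrahydro-2H-pyran-2-one
Product: 39 (5R,6R)-6-A-5-(dimethoxymethyl)-6-methyl-5-[(Z)-pent-3-en-1-yl]tetrahydro-2H-pyran-2-one
Conditions: H2 (1 atm), Pd/CaCO3 poisoned with Pb(OAc)2, quinoline, EtOAc, 23 °C
Reagents that add atoms: none
Why: Lindlar semihydrogenation adds H2 syn to the alkyne to give the Z alkene, and the poisoned catalyst should not reduce the trisubstituted C7=C8 alkene.

**Step 23**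
Reactants: 39 (5R,6R)-6-A-5-(dimethoxymethyl)-6-methyl-5-[(Z)-pent-3-en-1-yl]tetrahydro-2H-pyran-2-one
Product: 43 hexacyclic tertiary amine (2S,6R,11R,14S,15R,22S,25R,26S), via amino aldehyde 40 (not isolated), via iminium trifluoroacetate 41 (not isolated), via azomethine ylide 42 (not isolated)
Conditions: CF3CO2H, CH2Cl2, H2O (3 equiv), 0 → 23 °C; evaporate; MeCN, 4 Å molecular sieves, 23 °C; then CsF (4 equiv), 70 °C
Reagents that add atoms: none
Why: Acid removes the Boc group and the acetal, the freed secondary amine N4 condenses with the C26 aldehyde to a cyclic iminium salt that cannot tautomerise because C22 is quaternary, and fluoride then cleaves the C3–Si bond to leave the non-stabilised azomethine ylide C3–N4–C26, which adds to the tethered alkene. The closest known reaction type is the intramolecular [3+2] cycloaddition of a non-stabilised azomethine ylide, made by desilylation of an N-(silylmethyl)iminium ion, with an unactivated alkene. The piperidine (N4, C6, C14, C15, C22, C26) closes in the condensation by 6-exo-trig attack of N4 on C26; the cyclopentane (C22–C26) and the pyrrolidine (C2, C3, N4, C26, C25) close together in the concerted suprafacial cycloaddition, C26–C25 through the three-atom tether C23–C24 and C3–C2 across the dipole. C26 is controlled by C22, because the tether reaches only the ylide face that carries C23 (cis fusion, H26 cis to C21); C25 by the cis fusion of the new bicyclo[3.3.0] unit (H25 cis to H26); C2 by the Z geometry of the alkene, kept in the suprafacial addition (methyl cis to C24). The step needs the ylide to add to the Z alkene and not to the C7=C8 alkene or to a second ylide, which the five-membered-ring tether and the dilution secure, and it needs the iminium to form although the carbocycle must leave its chair, which the non-enolisable aldehyde and the six-membered closure should allow.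

**Step 24**
Reactants: 43 hexacyclic tertiary amine
Product: 44 CNP0566793.5 (N4-oxide of 43)
Conditions: m-CPBA (1.05 equiv), CH2Cl2, −78 → 0 °C
Reagents that add atoms: 3-chloroperoxybenzoic acid, OOC(=O)c1cccc(Cl)c1
Why: Peracid N-oxidation of a tertiary amine is much faster than epoxidation of the trisubstituted alkene, and the cage leaves the nitrogen lone pair only on the convex face (cis to H26), which fixes the configuration at N4.

**Compound list**

1 | 2-(3-bromopropyl)-1,3-dioxolane | BrCCCC1OCCO1 | starting material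
2 | cyclopent-2-en-1-one | O=C1C=CCC1 | starting material
3 | [3-(1,3-dioxolan-2-yl)propyl]magnesium bromide | Br[Mg]CCCC1OCCO1 | intermediate
4 | (S)-3-[3-(1,3-dioxolan-2-yl)propyl]cyclopentan-1-one | O=C1CC[C@@H](C1)CCCC1OCCO1 | intermediate
5 | 4-[(1S)-3-oxocyclopentyl]butanal | O=C1CC[C@@H](C1)CCCC=O | intermediate
6 | (3aS)-7-hydroxyoctahydro-1H-inden-1-one (mixture at C7 and C7a) | O=C1CC[C@@H]2CCCC(O)C12 | intermediate
7 | (3aS)-2,3,3a,4,5,6-hexahydro-1H-inden-1-one | O=C1CC[C@@H]2CCCC=C12 | intermediate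
8 | tert-butyl(dimethyl)[(7aS)-2,6,7,7a-tetrahydro-1H-inden-3-yloxy]silane | CC(C)(C)[Si](C)(C)OC1=C2C=CCC[C@H]2CC1 | intermediate
9 | acetaldehyde | CC=O | starting material
10 | (3aS,6S)-6-(1-hydroxyethyl)-2,3,3a,4,5,6-hexahydro-1H-inden-1-one (carbinol epimers) | O=C1CC[C@@H]2CC[C@H](C(C)O)C=C12 | intermediate
11 | (3aS,6S)-6-[1-(triethylsilyloxy)ethyl]-2,3,3a,4,5,6-hexahydro-1H-inden-1-one | O=C1CC[C@@H]2CC[C@H](C(C)O[Si](CC)(CC)CC)C=C12 | intermediate
12 | (1S,3aS,6S)-6-[1-(triethylsilyloxy)ethyl]-2,3,3a,4,5,6-hexahydro-1H-inden-1-ol | O[C@H]1CC[C@@H]2CC[C@H](C(C)O[Si](CC)(CC)CC)C=C12 | intermediate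
13 | trichloroacetyl isocyanate | O=C=NC(=O)C(Cl)(Cl)Cl | starting material
14 | N-(trichloroacetyl)carbamate of 12 | ClC(Cl)(Cl)C(=O)NC(=O)O[C@H]1CC[C@@H]2CC[C@H](C(C)O[Si](CC)(CC)CC)C=C12 | intermediate
15 | (1S,3aS,6S)-6-[1-(triethylsilyloxy)ethyl]-2,3,3a,4,5,6-hexahydro-1H-inden-1-yl carbamate | NC(=O)O[C@H]1CC[C@@H]2CC[C@H](C(C)O[Si](CC)(CC)CC)C=C12 | intermediate
16 | (1S,3aS,6S)-6-[1-(triethylsilyloxy)ethyl]-2,3,3a,4,5,6-hexahydro-1H-inden-1-yl cyanate | N#CO[C@H]1CC[C@@H]2CC[C@H](C(C)O[Si](CC)(CC)CC)C=C12 | intermediate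
17 | triethyl{1-[(4R,5S,7aR)-4-isocyanato-2,4,5,6,7,7a-hexahydro-1H-inden-5-yl]ethoxy}silane | O=C=N[C@H]1C2=CCC[C@@H]2CC[C@@H]1C(C)O[Si](CC)(CC)CC | intermediate
18 | tert-butyl N-{(4R,5S,7aR)-5-[1-(triethylsilyloxy)ethyl]-2,4,5,6,7,7a-hexahydro-1H-inden-4-yl}carbamate | CC(C)(C)OC(=O)N[C@H]1C2=CCC[C@@H]2CC[C@@H]1C(C)O[Si](CC)(CC)CC | intermediate
19 | (trimethylsilyl)methyl trifluoromethanesulfonate | C[Si](C)(C)COS(=O)(=O)C(F)(F)F | starting material
20 | tert-butyl N-{(4R,5S,7aR)-5-[1-(triethylsilyloxy)ethyl]-2,4,5,6,7,7a-hexahydro-1H-inden-4-yl}-N-[(trimethylsilyl)methyl]carbamate | C[Si](C)(C)CN(C(=O)OC(C)(C)C)[C@H]1C2=CCC[C@@H]2CC[C@@H]1C(C)O[Si](CC)(CC)CC | intermediate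
21 | tert-butyl N-[(4R,5S,7aR)-5-(1-hydroxyethyl)-2,4,5,6,7,7a-hexahydro-1H-inden-4-yl]-N-[(trimethylsilyl)methyl]carbamate | C[Si](C)(C)CN(C(=O)OC(C)(C)C)[C@H]1C2=CCC[C@@H]2CC[C@@H]1C(C)O | intermediate
22 | tert-butyl N-[(4R,5S,7aR)-5-acetyl-2,4,5,6,7,7a-hexahydro-1H-inden-4-yl]-N-[(trimethylsilyl)methyl]carbamate | C[Si](C)(C)CN(C(=O)OC(C)(C)C)[C@H]1C2=CCC[C@@H]2CC[C@@H]1C(C)=O | intermediate
23 | pent-3-yn-1-ol | CC#CCCO | starting material
24 | 5-iodopent-2-yne | CC#CCCI | intermediate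
25 | dimethyl malonate | COC(=O)CC(=O)OC | starting material
26 | dimethyl 2-(pent-3-yn-1-yl)propanedioate | CC#CCCC(C(=O)OC)C(=O)OC | intermediate
27 | methyl hept-5-ynoate | CC#CCCCC(=O)OC | intermediate
28 | methyl (3R)-3-A-3-hydroxy-2-(pent-3-yn-1-yl)butanoate (both C2 epimers) | C[Si](C)(C)CN(C(=O)OC(C)(C)C)[C@H]1C2=CCC[C@@H]2CC[C@@H]1[C@@](C)(O)C(CCC#CC)C(=O)OC | intermediate
29 | 3-bromoprop-1-ene (allyl bromide) | C=CCBr | starting material
30 | methyl (2R,3R)-2-allyl-3-A-3-hydroxy-2-(pent-3-yn-1-yl)butanoate | C[Si](C)(C)CN(C(=O)OC(C)(C)C)[C@H]1C2=CCC[C@@H]2CC[C@@H]1[C@@](C)(O)[C@](CC=C)(CCC#CC)C(=O)OC | intermediate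
31 | (2S,3R)-2-allyl-3-A-2-(pent-3-yn-1-yl)butane-1,3-diol | C[Si](C)(C)CN(C(=O)OC(C)(C)C)[C@H]1C2=CCC[C@@H]2CC[C@@H]1[C@@](C)(O)[C@](CC=C)(CCC#CC)CO | intermediate
32 | (2R,3R)-2-allyl-3-A-3-hydroxy-2-(pent-3-yn-1-yl)butanal | C[Si](C)(C)CN(C(=O)OC(C)(C)C)[C@H]1C2=CCC[C@@H]2CC[C@@H]1[C@@](C)(O)[C@](CC=C)(CCC#CC)C=O | intermediate
33 | (2R,3R)-3-allyl-2-A-3-(dimethoxymethyl)oct-6-yn-2-ol | C[Si](C)(C)CN(C(=O)OC(C)(C)C)[C@H]1C2=CCC[C@@H]2CC[C@@H]1[C@@](C)(O)[C@](CC=C)(CCC#CC)C(OC)OC | intermediate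
34 | B-alkyl-9-borabicyclo[3.3.1]nonane from hydroboration of the allyl group of 33 | C[Si](C)(C)CN(C(=O)OC(C)(C)C)[C@H]1C2=CCC[C@@H]2CC[C@@H]1[C@@](C)(O)[C@](CCCB2C3CCCC2CCC3)(CCC#CC)C(OC)OC | intermediate
35 | (4R,5R)-5-A-4-(dimethoxymethyl)-4-(pent-3-yn-1-yl)hexane-1,5-diol | C[Si](C)(C)CN(C(=O)OC(C)(C)C)[C@H]1C2=CCC[C@@H]2CC[C@@H]1[C@@](C)(O)[C@](CCCO)(CCC#CC)C(OC)OC | intermediate
36 | (4R,5R)-5-A-4-(dimethoxymethyl)-5-hydroxy-4-(pent-3-yn-1-yl)hexanal | C[Si](C)(C)CN(C(=O)OC(C)(C)C)[C@H]1C2=CCC[C@@H]2CC[C@@H]1[C@@](C)(O)[C@](CCC=O)(CCC#CC)C(OC)OC | intermediate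
37 | (5R,6R)-6-A-5-(dimethoxymethyl)-6-methyl-5-(pent-3-yn-1-yl)tetrahydro-2H-pyran-2-ol (anomers) | C[Si](C)(C)CN(C(=O)OC(C)(C)C)[C@H]1C2=CCC[C@@H]2CC[C@@H]1[C@@]1(C)OC(O)CC[C@]1(C(OC)OC)CCC#CC | intermediate
38 | (5R,6R)-6-A-5-(dimethoxymethyl)-6-methyl-5-(pent-3-yn-1-yl)tetrahydro-2H-pyran-2-one | C[Si](C)(C)CN(C(=O)OC(C)(C)C)[C@H]1C2=CCC[C@@H]2CC[C@@H]1[C@@]1(C)OC(=O)CC[C@]1(C(OC)OC)CCC#CC | intermediate
39 | (5R,6R)-6-A-5-(dimethoxymethyl)-6-methyl-5-[(Z)-pent-3-en-1-yl]tetrahydro-2H-pyran-2-one | C[Si](C)(C)CN(C(=O)OC(C)(C)C)[C@H]1C2=CCC[C@@H]2CC[C@@H]1[C@@]1(C)OC(=O)CC[C@]1(C(OC)OC)CC/C=C\C | intermediate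
40 | (2R,3R)-2-methyl-6-oxo-3-[(Z)-pent-3-en-1-yl]-2-{(4R,5S,7aR)-4-[(trimethylsilylmethyl)amino]-2,4,5,6,7,7a-hexahydro-1H-inden-5-yl}tetrahydro-2H-pyran-3-carbaldehyde | C[Si](C)(C)CN[C@H]1C2=CCC[C@@H]2CC[C@@H]1[C@@]1(C)OC(=O)CC[C@]1(C=O)CC/C=C\C | intermediate
41 | cyclic N4=C26 iminium trifluoroacetate formed from 40 (N-trimethylsilylmethyl) | C[Si](C)(C)C[N+]3[C@H]1C2=CCC[C@@H]2CC[C@@H]1[C@@]1(C)OC(=O)CC[C@]1(C=3)CC/C=C\C.[O-]C(=O)C(F)(F)F | intermediate
42 | azomethine ylide (C3 carbanion on the N4=C26 iminium) | [CH2-][N+]3[C@H]1C2=CCC[C@@H]2CC[C@@H]1[C@@]1(C)OC(=O)CC[C@]1(C=3)CC/C=C\C | intermediate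
43 | hexacyclic tertiary amine (2S,6R,11R,14S,15R,22S,25R,26S) | C[C@@H]1CN2[C@H]3C4=CCC[C@@H]4CC[C@@H]3[C@@]3(C)OC(=O)CC[C@]34CC[C@H]1[C@@H]42 | intermediate
44 | CNP0566793.5, N4-oxide of 43 (oxygen cis to H26) | C[C@@H]1C[N@+]2([O-])[C@H]3C4=CCC[C@@H]4CC[C@@H]3[C@@]3(C)OC(=O)CC[C@]34CC[C@H]1[C@@H]42 | target

**Step count and risks**

Total step count: 24. Longest linear sequence: 21 steps (steps 1–11 and 15–24, from 1 and 2 to 44); steps 12–14 are a side branch.

Steps most likely to fail: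

1. Step 4. The facial selectivity at C14 rests on 1,4-induction from C11 through a nearly flat dienol ether, so attack on the wrong ring face may compete and give the C14 epimer.
 Fallback: a Diels–Alder construction of the six-membered ring, which sets out from 2 and comes back at 12. Cyclopent-2-en-1-one 2 is iodinated (I2, pyridine) to 2-iodocyclopent-2-en-1-one F1, reduced with BH3·SMe2 and the (R)-CBS oxazaborolidine to (S)-2-iodocyclopent-2-en-1-ol F2, and acetylated to (S)-2-iodocyclopent-2-en-1-yl acetate F3. But-3-yn-2-ol is silylated to triethyl(but-3-yn-2-yloxy)silane F4 and hydroborated with pinacolborane (Cp2Zr(H)Cl cat.) to the (E)-alkenylboronate F5. Suzuki coupling of F3 and F5 (Pd(PPh3)4, K3PO4, dioxane/H2O) should give the semicyclic (E)-diene acetate F6. Heating F6 with phenyl vinyl sulfone (toluene, 120 °C) should give the sulfonyl cycloadduct F7; its regio- and sulfone epimers converge when Na(Hg)/Na2HPO4 removes the sulfonyl group to give the acetate F8, and K2CO3/MeOH then releases alcohol 12. Here H11 and H14 are cis by necessity (suprafacial addition to the E diene), and approach anti to the allylic acetate places both cis to the C8 oxygen.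

2. Step 15. Felkin–Anh discrimination between the two faces of the C15 ketone may be weak on the conformationally mobile ring, and enolisation of the methyl ketone may compete with addition.
 Fallback: reagent-controlled epoxidation in place of substrate-controlled carbonyl addition, which sets out from 22 and comes back at 28. Horner–Wadsworth–Emmons olefination of 22 (trimethyl phosphonoacetate, NaH) gives the (E)-enoate F9, and i-Bu2AlH reduces it to the allylic alcohol F10. Sharpless epoxidation (Ti(Oi-Pr)4, D-(−)-diethyl tartrate, t-BuOOH) gives the (2R,3R)-epoxy alcohol F11, the tartrate deciding the C15 configuration. NaAlH2(OCH2CH2OMe)2 opens the epoxide at C22 to the 1,3-diol F12. Oxidation with TEMPO/PhI(OAc)2 gives the hydroxy aldehyde F13, NaClO2 oxidation gives the hydroxy acid F14, and Me3SiCHN2 gives the methyl β-hydroxy ester F15. Fráter–Seebach alkylation of F15 with 5-iodopent-2-yne 24 returns 28.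

3. Step 16. Alkylation at C22 next to the tertiary alkoxide creates two adjacent fully substituted carbons and may be slow, so that retro-aldol cleavage of the aldolate gains ground.
 Fallback: intramolecular delivery of the allyl group, which sets out from 28 and comes back at 30. Transesterification of 28 with allyl alcohol (Ti(OEt)4 cat.) gives the allyl ester F16. Its dianion (LiN(i-Pr)2, then Me3SiCl, −78 → 23 °C) should undergo the Ireland–Claisen rearrangement through the same alkoxide–enolate chelate, allyl again entering on the methyl face, to give the acid F17. Esterification with Me3SiCHN2 returns 30.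

**Further compounds**

F1 | step 4 | 2-iodocyclopent-2-en-1-one | O=C1CCC=C1I
F2 | step 4 | (S)-2-iodocyclopent-2-en-1-ol | O[C@H]1CCC=C1I
F3 | step 4 | (S)-2-iodocyclopent-2-en-1-yl acetate | CC(=O)O[C@H]1CCC=C1I
F4 | step 4 | triethyl(but-3-yn-2-yloxy)silane | C#CC(C)O[Si](CC)(CC)CC
F5 | step 4 | (E)-4,4,5,5-tetramethyl-2-[3-(triethylsilyloxy)but-1-en-1-yl]-1,3,2-dioxaborolane | CC(O[Si](CC)(CC)CC)/C=C/B1OC(C)(C)C(C)(C)O1
F6 | step 4 | (S)-2-[(E)-3-(triethylsilyloxy)but-1-en-1-yl]cyclopent-2-en-1-yl acetate | CC(=O)O[C@H]1CCC=C1/C=C/C(C)O[Si](CC)(CC)CC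
F7 | step 4 | (1S,3aR,6S)-5-(phenylsulfonyl)-6-[1-(triethylsilyloxy)ethyl]-2,3,3a,4,5,6-hexahydro-1H-inden-1-yl acetate (one regioisomer drawn) | CC(=O)O[C@H]1CC[C@@H]2CC(S(=O)(=O)c3ccccc3)[C@H](C(C)O[Si](CC)(CC)CC)C=C12
F8 | step 4 | (1S,3aS,6S)-6-[1-(triethylsilyloxy)ethyl]-2,3,3a,4,5,6-hexahydro-1H-inden-1-yl acetate | CC(=O)O[C@H]1CC[C@@H]2CC[C@H](C(C)O[Si](CC)(CC)CC)C=C12
F9 | step 15 | methyl (E)-3-{(4R,5R,7aR)-4-[(tert-butoxycarbonyl)(trimethylsilylmethyl)amino]-2,4,5,6,7,7a-hexahydro-1H-inden-5-yl}but-2-enoate | C[Si](C)(C)CN(C(=O)OC(C)(C)C)[C@H]1C2=CCC[C@@H]2CC[C@@H]1/C(C)=C/C(=O)OC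
F10 | step 15 | (E)-3-{(4R,5R,7aR)-4-[(tert-butoxycarbonyl)(trimethylsilylmethyl)amino]-2,4,5,6,7,7a-hexahydro-1H-inden-5-yl}but-2-en-1-ol | C[Si](C)(C)CN(C(=O)OC(C)(C)C)[C@H]1C2=CCC[C@@H]2CC[C@@H]1/C(C)=C/CO
F11 | step 15 | [(2R,3R)-3-A-3-methyloxiran-2-yl]methanol | C[Si](C)(C)CN(C(=O)OC(C)(C)C)[C@H]1C2=CCC[C@@H]2CC[C@@H]1[C@@]2(C)O[C@@H]2CO
F12 | step 15 | (3S)-3-A-butane-1,3-diol | C[Si](C)(C)CN(C(=O)OC(C)(C)C)[C@H]1C2=CCC[C@@H]2CC[C@@H]1[C@@](C)(O)CCO
F13 | step 15 | (3S)-3-A-3-hydroxybutanal | C[Si](C)(C)CN(C(=O)OC(C)(C)C)[C@H]1C2=CCC[C@@H]2CC[C@@H]1[C@@](C)(O)CC=O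
F14 | step 15 | (3S)-3-A-3-hydroxybutanoic acid | C[Si](C)(C)CN(C(=O)OC(C)(C)C)[C@H]1C2=CCC[C@@H]2CC[C@@H]1[C@@](C)(O)CC(=O)O
F15 | step 15 | methyl (3S)-3-A-3-hydroxybutanoate | C[Si](C)(C)CN(C(=O)OC(C)(C)C)[C@H]1C2=CCC[C@@H]2CC[C@@H]1[C@@](C)(O)CC(=O)OC
F16 | step 16 | allyl (3R)-3-A-3-hydroxy-2-(pent-3-yn-1-yl)butanoate | C[Si](C)(C)CN(C(=O)OC(C)(C)C)[C@H]1C2=CCC[C@@H]2CC[C@@H]1[C@@](C)(O)C(CCC#CC)C(=O)OCC=C
F17 | step 16 | (2R,3R)-2-allyl-3-A-3-hydroxy-2-(pent-3-yn-1-yl)butanoic acid | C[Si](C)(C)CN(C(=O)OC(C)(C)C)[C@H]1C2=CCC[C@@H]2CC[C@@H]1[C@@](C)(O)[C@](CC=C)(CCC#CC)C(=O)O
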